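The synthesis rests on cutting ring A between C1, the carbon that carries the ether oxygen, and C2, the carbon that carries the pentyl chain. Ring A, with O-aryl at C1, pentyl at C2 and hydroxyls at C4 and C6, is the pattern an aldol aromatisation of a 1-aryloxy-2,4,6-triketone leaves behind, so the crowded diaryl ether need not be made by aryl–oxygen coupling. In a single operation hydroxide unmasks a 4-pyranone to this triketone, forms C1–C2, closes ring A and aromatises it. The precursor 14 is the ring B salicylate ester O-alkylated with 2-(chloromethyl)-6-pentyl-4-pyranone, its future C1 still an sp3 methylene.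

Key step: step 11

Remark 1: the target has no stereocentre and is achiral, so there is no enantiomer to select and no stereocontrol is needed.
Remark 2: a methyl benzoate with an ortho ketone is cleaved quickly by hydroxide through participation of the ketone, so the key step is planned to end at the free acid 18 (a carboxylate also cannot suffer Dieckmann attack), and the methyl ester is restored in step 12.

Step 1
Reactants: 1 nonane-2,4-dione; 2 ethyl 2-(benzyloxy)acetate
Product: 4 1-(benzyloxy)undecane-2,4,6-trione, via dilithium dianion of nonane-2,4-dione 3 (not isolated)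
Conditions: 1 (2.1 equiv), LDA (commercial solution, 4.2 equiv), THF, −78 → 0 °C; then 2 (1 equiv), 0 °C → rt; 1 M HCl
Reagents that add atoms: none
Why: Two equivalents of LDA remove the central and then the methyl proton of the β-diketone (the less substituted terminus), and the terminal carbanion of 3 undergoes Claisen-type C-acylation by the activated α-alkoxy ester, the second equivalent of 3 taking up the acidic proton of the new triketone.

Step 2
Reactants: 4 1-(benzyloxy)undecane-2,4,6-trione
Product: 5 2-[(benzyloxy)methyl]-6-pentyl-4H-pyran-4-one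
Conditions: p-TsOH·H2O (cat.), toluene, reflux, Dean–Stark
Reagents that add atoms: none
Why: Acid-catalysed cyclodehydration of a 2,4,6-triketone (enol oxygen adds to the distal carbonyl, then water is lost) is the standard entry to 2,6-disubstituted 4-pyranones, and the benzyl ether keeps the C1 oxygen from closing a furanone instead.

Step 3
Reactants: 5 2-[(benzyloxy)methyl]-6-pentyl-4H-pyran-4-one
Product: 6 2-(hydroxymethyl)-6-pentyl-4H-pyran-4-one
Conditions: BCl3 (3 equiv), CH2Cl2, −78 → 0 °C; then MeOH
Reagents that add atoms: none
Why: Lewis-acid ether cleavage in which BCl3 removes the benzyl group as benzyl chloride at the stabilised benzylic carbon, avoiding hydrogenation conditions that could saturate the pyranone double bonds; the excess covers complexation of the pyranone carbonyl.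

Step 4
Reactants: 6 2-(hydroxymethyl)-6-pentyl-4H-pyran-4-one
Product: 7 2-(chloromethyl)-6-pentyl-4H-pyran-4-one
Conditions: SOCl2, CH2Cl2, 0 °C → rt
Reagents that add atoms: thionyl chloride, O=S(Cl)Cl
Why: Deoxychlorination of an activated primary alcohol through its chlorosulfite, as in the conversion of kojic acid into its chloromethyl derivative.

Step 5
Reactants: 8 3,5-dimethoxybenzoic acid
Product: 9 1-(3,5-dimethoxyphenyl)pentan-1-one
Conditions: n-BuLi (2.2 equiv), THF, −78 → 0 °C; inverse quench into 1 M HCl
Reagents that add atoms: n-butyllithium, [Li]CCCC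
Why: Addition of an alkyllithium to a lithium carboxylate stops at the ketone stage because the tetrahedral dilithium adduct does not collapse until the acidic quench; the first equivalent only deprotonates the acid.

Step 6
Reactants: 9 1-(3,5-dimethoxyphenyl)pentan-1-one
Product: 10 2,4-dimethoxy-6-pentanoylbenzaldehyde
Conditions: Cl2CHOMe, TiCl4, CH2Cl2, −78 → 0 °C; then 1 M HCl
Reagents that add atoms: dichloromethyl methyl ether, COC(Cl)Cl; water, O
Why: Rieche formylation (Friedel–Crafts type) at the ring position ortho to the acyl group, which is para to one methoxy and ortho to the other and is the usual site of electrophilic attack in 3,5-dimethoxyaryl carbonyl compounds; the cold Lewis-acid conditions should leave the enolisable ketone alone.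

Step 7
Reactants: 10 2,4-dimethoxy-6-pentanoylbenzaldehyde
Product: 11 2,4-dimethoxy-6-pentanoylbenzoic acid (may sit partly as its ring lactol tautomer)
Conditions: NaClO2, NaH2PO4, 2-methyl-2-butene, t-BuOH/H2O, rt
Reagents that add atoms: sodium chlorite, [Na+].[O-]Cl=O
Why: Pinnick oxidation converts the aryl aldehyde to the acid with chlorous acid while 2-methyl-2-butene traps hypochlorous acid, so neither the electron-rich ring nor the ketone is chlorinated.

Step 8
Reactants: 11 2,4-dimethoxy-6-pentanoylbenzoic acid
Product: 12 methyl 2,4-dimethoxy-6-pentanoylbenzoate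
Conditions: MeI, K2CO3, DMF, rt
Reagents that add atoms: iodomethane, CI
Why: SN2 O-alkylation of the carboxylate, which gives the open-chain (normal) methyl ester and not the cyclic pseudo-ester that acid-catalysed esterification of a 2-acylbenzoic acid would favour.

Step 9
Reactants: 12 methyl 2,4-dimethoxy-6-pentanoylbenzoate
Product: 13 methyl 2-hydroxy-4-methoxy-6-pentanoylbenzoate
Conditions: BCl3 (2 equiv), CH2Cl2, −78 → 0 °C; aq. work-up
Reagents that add atoms: none
Why: Chelation-controlled demethylation in which BCl3 bound to the ester carbonyl cleaves only the ortho methyl ether through a six-membered chelate, the para methoxy and the ketone (which has no ortho ether) being left, as is established for 2,4-dimethoxy-6-substituted benzoates.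

Step 10
Reactants: 13 methyl 2-hydroxy-4-methoxy-6-pentanoylbenzoate; 7 2-(chloromethyl)-6-pentyl-4H-pyran-4-one
Product: 14 methyl 4-methoxy-2-[(4-oxo-6-pentyl-4H-pyran-2-yl)methoxy]-6-pentanoylbenzoate
Conditions: K2CO3, KI (cat.), DMF, 50 °C
Reagents that add atoms: none
Why: Williamson etherification in which the phenoxide of 13 displaces chloride from the activated, allylic-type chloromethyl carbon of 7 (SN2, iodide catalysis), so the ether carbon is attached as an sp3 centre under mild base that neither enolises the ketone nor opens the pyranone.

Step 11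
Reactants: 14 methyl 4-methoxy-2-[(4-oxo-6-pentyl-4H-pyran-2-yl)methoxy]-6-pentanoylbenzoate
Product: 18 2-(2,4-dihydroxy-6-pentylphenoxy)-4-methoxy-6-pentanoylbenzoic acid, via pyranone carboxylic acid 15 (not isolated), via open-chain triketone acid 16 (not isolated), via cyclic aldol adduct 17 (not isolated)
Conditions: 1 M KOH, H2O/1,4-dioxane, Ar, rt; then 3 M KOH, 60 °C, Ar; then 2 M HCl, 0 °C, to pH 2
Reagents that add atoms: potassium hydroxide, [K+].[OH-]
Why: Hydroxide should first cleave the methyl ester with help from the ortho ketone, so that ring B carries an inert carboxylate (15) before hydroxide adds at an oxygen-bearing ring carbon of the pyranone and E1cB ring opening releases the enolised triketone 16. In the polyanion of 16 the aryloxy-bearing C1 methylene is enolised and adds to the C6 (pentyl) ketone in a 6-(enolendo)-exo-trig aldol, forming the bond that becomes ring A C1–C2 and giving 17, which loses water and tautomerises to the resorcinol, so the sequence ends irreversibly. The closest known reactions are the alkali conversion of 2,6-dimethyl-4-pyranone through heptane-2,4,6-trione into orcinol and the aldol cyclisation of 2,4,6-triketones to 5-alkylresorcinols. No stereocentre remains, since the two aldol centres of 17 vanish on aromatisation. The step needs C1, and not the C7 methylene of the pentyl chain, to act as the nucleophile: the aryloxy group makes C1 the more acidic terminal position. Both ring B electrophiles are out of reach, the ester being a carboxylate and the aryl ketone sitting meta to the ether oxygen, where no unstrained ring can form.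

Step 12
Reactants: 18 2-(2,4-dihydroxy-6-pentylphenoxy)-4-methoxy-6-pentanoylbenzoic acid
Product: 19 methyl 2-(2,4-dihydroxy-6-pentylphenoxy)-4-methoxy-6-pentanoylbenzoate
Conditions: MeI (1.1 equiv), KHCO3 (1.2 equiv), DMF, rt
Reagents that add atoms: iodomethane, CI
Why: Chemoselective SN2 methylation of the carboxylate, since bicarbonate deprotonates the carboxylic acid but not the resorcinol hydroxyls, and the open-chain carboxylate gives the normal ester.

Compound list
1 | nonane-2,4-dione | CCCCCC(=O)CC(C)=O | starting material
2 | ethyl 2-(benzyloxy)acetate | CCOC(=O)COCc1ccccc1 | starting material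
3 | dilithium dianion of nonane-2,4-dione (terminal dienediolate, formed in the flask) | [Li+].[Li+].C=C([O-])C=C([O-])CCCCC | intermediate
4 | 1-(benzyloxy)undecane-2,4,6-trione | CCCCCC(=O)CC(=O)CC(=O)COCc1ccccc1 | intermediate
5 | 2-[(benzyloxy)methyl]-6-pentyl-4H-pyran-4-one | CCCCCC1=CC(=O)C=C(COCc2ccccc2)O1 | intermediate
6 | 2-(hydroxymethyl)-6-pentyl-4H-pyran-4-one | CCCCCC1=CC(=O)C=C(CO)O1 | intermediate
7 | 2-(chloromethyl)-6-pentyl-4H-pyran-4-one | CCCCCC1=CC(=O)C=C(CCl)O1 | intermediate
8 | 3,5-dimethoxybenzoic acid | COc1cc(OC)cc(C(=O)O)c1 | starting material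
9 | 1-(3,5-dimethoxyphenyl)pentan-1-one | CCCCC(=O)c1cc(OC)cc(OC)c1 | intermediate
10 | 2,4-dimethoxy-6-pentanoylbenzaldehyde | CCCCC(=O)c1cc(OC)cc(OC)c1C=O | intermediate
11 | 2,4-dimethoxy-6-pentanoylbenzoic acid | CCCCC(=O)c1cc(OC)cc(OC)c1C(=O)O | intermediate
12 | methyl 2,4-dimethoxy-6-pentanoylbenzoate | CCCCC(=O)c1cc(OC)cc(OC)c1C(=O)OC | intermediate
13 | methyl 2-hydroxy-4-methoxy-6-pentanoylbenzoate | CCCCC(=O)c1cc(OC)cc(O)c1C(=O)OC | intermediate
14 | methyl 4-methoxy-2-[(4-oxo-6-pentyl-4H-pyran-2-yl)methoxy]-6-pentanoylbenzoate | CCCCCC1=CC(=O)C=C(COc2cc(OC)cc(C(=O)CCCC)c2C(=O)OC)O1 | intermediate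
15 | 4-methoxy-2-[(4-oxo-6-pentyl-4H-pyran-2-yl)methoxy]-6-pentanoylbenzoic acid (present as its potassium salt, formed in the flask) | CCCCCC1=CC(=O)C=C(COc2cc(OC)cc(C(=O)CCCC)c2C(=O)O)O1 | intermediate
16 | 4-methoxy-6-pentanoyl-2-[(2,4,6-trioxoundecyl)oxy]benzoic acid (present as its enolised potassium salt, formed in the flask) | CCCCCC(=O)CC(=O)CC(=O)COc1cc(OC)cc(C(=O)CCCC)c1C(=O)O | intermediate
17 | 2-[(2-hydroxy-4,6-dioxo-2-pentylcyclohexyl)oxy]-4-methoxy-6-pentanoylbenzoic acid (diastereomer mixture, formed in the flask) | CCCCCC1(O)CC(=O)CC(=O)C1Oc1cc(OC)cc(C(=O)CCCC)c1C(=O)O | intermediate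
18 | 2-(2,4-dihydroxy-6-pentylphenoxy)-4-methoxy-6-pentanoylbenzoic acid | CCCCCc1cc(O)cc(O)c1Oc1cc(OC)cc(C(=O)CCCC)c1C(=O)O | intermediate
19 | methyl 2-(2,4-dihydroxy-6-pentylphenoxy)-4-methoxy-6-pentanoylbenzoate | CCCCCc1cc(O)cc(O)c1Oc1cc(OC)cc(C(=O)CCCC)c1C(=O)OC | target

Total step count: 12
Longest linear sequence: 8 steps (steps 5 to 12, from 8 to 19); the pyranone branch (steps 1 to 4) joins at step 10.

Steps most likely to fail

Step 11. Terminal enolisation may take place on the pentyl side, so that the aldol closes in the other direction, or hydroxide may fragment the triketone by retro-Claisen cleavage before it cyclises. The fallback gives up ring construction and makes the aryl–oxygen bond by copper catalysis, setting out from phenol 13. Commercial olivetol (5-pentylresorcinol, CCCCCc1cc(O)cc(O)c1) would be benzylated (BnBr, K2CO3, DMF) to 1,3-bis(benzyloxy)-5-pentylbenzene F1. Iodination of F1 with NIS (MeCN, cat. TFA) should occur at the position between pentyl and benzyloxy, para to the other benzyloxy, to give 1,5-bis(benzyloxy)-2-iodo-3-pentylbenzene F2. An Ullmann ether synthesis of F2 with 13 (CuI, picolinic acid, K3PO4, DMSO, 100 °C) should give methyl 2-[2,4-bis(benzyloxy)-6-pentylphenoxy]-4-methoxy-6-pentanoylbenzoate F3. Hydrogenolysis of the two benzyl ethers (H2, Pd/C, EtOAc, rt, stopped after two equivalents) comes back to the route at the target 19.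

Step 1. Proton transfer from the enolisable α-alkoxy ester to the strongly basic dianion may quench the nucleophile and stall the acylation. The fallback sets out from 1, again through dianion 3, and replaces the ester by an aldehyde, whose addition is much faster than proton transfer. Reaction of 3 with 2-(benzyloxy)acetaldehyde (O=CCOCc1ccccc1) at −78 °C should give racemic 1-(benzyloxy)-2-hydroxyundecane-4,6-dione F4. Oxidation of its secondary alcohol with IBX (EtOAc, 75 °C) comes back to the route at triketone 4.

Step 6. Formylation may go to the position between the two methoxy groups, or the Lewis acid and the chloro ether may engage the enolisable ketone. The fallback sets out from ketone 9 and brings in the carboxyl carbon by halogenation and carbonylation. NBS (MeCN, rt) should brominate ortho to the acyl group to give 1-(2-bromo-3,5-dimethoxyphenyl)pentan-1-one F5. Palladium-catalysed methoxycarbonylation of F5 (Pd(OAc)2, Xantphos, CO 1 atm, MeOH, Et3N, 70 °C) comes back to the route at ester 12, passing over 10 and 11.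

Further compounds
F1 | step 11 | 1,3-bis(benzyloxy)-5-pentylbenzene | CCCCCc1cc(OCc2ccccc2)cc(OCc2ccccc2)c1
F2 | step 11 | 1,5-bis(benzyloxy)-2-iodo-3-pentylbenzene | CCCCCc1cc(OCc2ccccc2)cc(OCc2ccccc2)c1I
F3 | step 11 | methyl 2-[2,4-bis(benzyloxy)-6-pentylphenoxy]-4-methoxy-6-pentanoylbenzoate | CCCCCc1cc(OCc2ccccc2)cc(OCc2ccccc2)c1Oc1cc(OC)cc(C(=O)CCCC)c1C(=O)OC
F4 | step 1 | 1-(benzyloxy)-2-hydroxyundecane-4,6-dione (racemic) | CCCCCC(=O)CC(=O)CC(O)COCc1ccccc1
F5 | step 6 | 1-(2-bromo-3,5-dimethoxyphenyl)pentan-1-one | CCCCC(=O)c1cc(OC)cc(OC)c1Br
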